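The runs stem from a simulated flask with made-up constants, and the scatter is random.

Three of the suspects have partner on their left side: the making of catalyst, the making of target and the loss to uncatalysed product. If each is first order in it, the ratio of their rates does not move with [partner], and, for fixed charges of substrate and precatalyst, [partner] sets how fast one and the same course is run, as long as it stays near its charge.

| setting | delta | beta | eta | Tuesday's | Wednesday's |
|---|---|---|---|---|---|
| substrate | 25 mM | 92 mM | 20 mM | 20 mM | 60 mM |
| partner | 50 mM | 50 mM | 130 mM | 50.0 mM | 200 mM |
| precatalyst | 11 µM | 11 µM | 11 µM | 11 µM | 11 µM |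
| remark | run made earlier | run made earlier | run made earlier |  |  |
| time |  |  |  | 40 h | 40 h |

| run | time / h | target / % |
|---|---|---|
| delta | 2.50 | 3 |
| delta | 4.00 | 3 |
| delta | 8.00 | 1 |
| delta | 15.0 | 8 |
| delta | 30.0 | 26 |
| beta | 2.50 | 4 |
| beta | 4.00 | 2 |
| beta | 8.00 | 1 |
| beta | 15.0 | 4 |
| beta | 30.0 | 9 |
| eta | 2.50 | 4 |
| eta | 4.00 | 4 |
| eta | 8.00 | 17 |
| eta | 15.0 | 43 |
| eta | 30.0 | 79 |

(scatter of a reading: 2 percentage points)

- the analysis behind the earlier runs scatters by 2 percentage points, standard deviation
- on the list of suspects stand: target -> over-reaction product; partner + precatalyst -> catalyst + spent reagent; substrate + partner -> uncatalysed product; substrate + partner + catalyst -> target + catalyst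

- the flask that ends with the higher amount of target, in percent of the substrate charged, or "neither" when 2 percentage points or less lies between them (Tuesday's / Wednesday's / neither)
- final target, as a percentage of the substrate charged, in Tuesday's
- final target, as a percentage of the substrate charged, in Wednesday's

The next run has to be chosen: which recipe to charge, and whether its time is needed. Tuesday's stands at 15.4 h of eta time, the hours eta needs for the same product of [partner] and time. Delta's last reading, at 11.5 h of eta time, gives 26 %, between eta's 17 % and 43 %, so this clock passes a rough test, though delta's [substrate] is not eta's. Tuesday's has eta's [substrate] and [precatalyst], so I reckon 43 %, the reading at 15.0 h.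

Wednesday's stands at 61.5 h of eta time, but with a different charge. Delta and beta, at equal eta time, made 6.50 mM and 8.28 mM of target from very different charges, so I count target in mM. Delta's readings grow 3.25 times when its time doubles, roughly as the square of time. On that estimate eta's reading scales to 145 mM for Wednesday's, more than the 60 mM charged. I put the crossing near 25.8 h of Wednesday's own time, earlier than its 40 h: before it I expect the clock to govern, after it the charge. So I charge Wednesday's, keep its time, and put its end near eta's 79 %.

The forecast gives 41 % for Tuesday's and 66 % for Wednesday's, so Wednesday's, holding that “conversion should approach completion” in Wednesday's, with some yield lost.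

The flasks give 42.0 % in Tuesday's and 76.8 % in Wednesday's, so Wednesday's.

    target → over-reaction product (k = 1.09 × 10⁻⁵ h⁻¹)
    partner + precatalyst → catalyst + spent reagent (k = 0.211 M⁻¹ h⁻¹)
    substrate + partner → uncatalysed product (k = 0.104 M⁻¹ h⁻¹)
    substrate + partner + catalyst → target + catalyst, rate k4*[substrate]*[partner]*[catalyst]/(1 + ([substrate]/sat4)) (14.2 mM, k = 3.70 × 10⁵ M⁻² h⁻¹)

In Tuesday's, which ends at 15.4 h of eta time, the making of target uses substrate 4.4 times as fast as the loss to uncatalysed product at 25.0 h and 7.7 times as fast at 40.0 h, and 44 % of the substrate is still there. Wednesday's, which ends at 61.5 h of eta time, has its substrate, the limiting reagent, down to 0.012 % at 40.0 h, with 23.2 % as uncatalysed product, and at 400 h its target still stands at 76.5 %.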